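In a one-step world the substrate that goes is the target that comes, and the best moment is simply the last one. This flask may run up to 4.0 h, and to find its moment of most target I went to the spring run, which is this very flask followed so far.

in all of them: catalyst 0.05 mol%; added ligand 28 µM
- spring: substrate 0.010 M; reagent 1.1 equiv; the very flask that is asked about, followed so far
- dusk: substrate 0.015 M; reagent 1.1 equiv; run made earlier
- flask: substrate 0.010 M; reagent 1.10 equiv; time 4.0 h

spring run (percent of the substrate charged)

| time / min | target / % | substrate / % |
|---|---|---|
| 15.0 | 44 | 27 |
| 25.0 | 49 | 15 |
| 40.0 | 51 | 13 |
| 60.0 | 48 | 11 |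
| 90.0 | 49 | 9 |

dusk run (percent of the substrate charged)

| time / h | target / % | substrate / % |
|---|---|---|
| 0.250 | 49 | 17 |
| 0.417 | 52 | 11 |
| 0.833 | 58 | 10 |
| 1.50 | 58 | 6 |
| 3.00 | 56 | 3 |

(standard deviation of a reading: 1.5 percentage points)

- percent here means substrate units held: one side product counts as two
- what is said of target includes crystals
- crystals is a solid; its amount is given per volume of the solution
- reactions considered so far: substrate + reagent <-> target; substrate + reagent <-> isomer of the product; target + catalyst <-> isomer of the product + catalyst; catalyst + added ligand <-> idle complex; crystals <-> target; substrate + target -> side product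

- the moment within 4.0 h at which there is most target
- the amount of target, in percent of the substrate charged, at that time

Substrate is the limiting reagent, charged against 1.10 equiv of reagent, so I wrote its balance. The last spring reading left 42.0% of the charge as neither substrate nor target; I called that part the leak, L, and it sits in isomer of the product and side product. Target rises while substrate falls faster than L rises, and sinks when L rises faster.

Between 25.0 min and 90.0 min in the spring run, L rose by 6 percentage points and substrate fell by 6 points, so the two were level within the scatter and target stood still. I therefore put the peak inside that window, at its midpoint, 0.958 h, and took the mean of the spring target readings there, 49.2%.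

The forecast said 1 h (0.6 h to 2.5 h) and 50% (48% to 54%), adding “The maximum is broad”; its yield stood above my figure.

The flask gave 50.0% at 0.985 h.

    substrate + reagent ⇌ target (K = 190 M⁻¹, k = 0.192 M⁻¹ s⁻¹)
    substrate + reagent ⇌ isomer of the product (K = 235 M⁻¹, k = 0.0573 M⁻¹ s⁻¹)
    target + catalyst ⇌ isomer of the product + catalyst, rate k3*[catalyst]*[target] forward; the back reaction follows from the equilibrium constant (k = 12.1 M⁻¹ s⁻¹)
    catalyst + added ligand ⇌ idle complex, settled at all times (K = 61000 M⁻¹)
    crystals ⇌ target, rate k5*(cs5 - [target]) while solid is left; crystals form when [target] > cs5 (solubility = 0.560 mM, k = 0.0138 s⁻¹)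
    substrate + target → side product (k = 0.215 M⁻¹ s⁻¹)

Target stood at 48.2% after 0.493 h and at 48.1% after 1.97 h. The leak, read at 42.0% at the last spring reading, stood at 53.6% in the flask after 4.00 h. The neighbour with 0.0025 M of substrate held 6.28% target and 22.7% substrate after 4.00 h, so its leak came to 71.0%, above the flask's 53.6%.

The earlier runs and the new flask were computed from invented constants; noise was put on by code.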